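**Retrosynthetic overview**
1. Both tetrahydrofuran rings are closed last, in one pot, by O-alkylation at the primary carbons C4 and C8 of an acyclic 1,4-dimesylate (ring A: C2–O–C4; ring B: C6–O–C8), so no benzylic C–O bond is ever broken.
2. The dimesylate comes from reduction of a trans-3,4-disubstituted γ-butyrolactone, whose C1–C2 bond is made by an anti-selective intermolecular aldol of the lithium enolate of lactone 16 with silyl-protected vanillin 18 (sets C1 and C2, the endo aryl).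
3. Lactone 16 comes from an Evans syn-aldol of N-pentenoyl oxazolidinone 4 with O-benzylvanillin 5 (sets C5 and C6, the exo aryl), then auxiliary reduction, alkene cleavage and lactol oxidation.
4. The phenols are told apart by a benzyl → prenyl exchange at the lactone stage (after the alkene cleavage); the other phenol travels as a TIPS ether and is freed by fluoride in the ring-closing step.

Assumption: the SMILES is read as the (1R,3aR,4S,6aR)-furo[3,4-c]furan (epipinoresinol type), with the 4-hydroxy-3-methoxyphenyl ring endo and the prenyloxy ring exo. Positions are numbered as 3,7-dioxabicyclo[3.3.0]octane: C1/C5 ring fusion, C2 the hydroxyaryl carbon, C6 the prenyloxyaryl carbon, C4 (on C5) and C8 (on C1) the CH2 groups.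

Abbreviations: ArBn = 4-benzyloxy-3-methoxyphenyl; ArPren = 3-methoxy-4-(3-methylbut-2-enyloxy)phenyl; ArTIPS = 3-methoxy-4-(triisopropylsilyloxy)phenyl; TBS = tert-butyldimethylsilyl; TIPS = triisopropylsilyl; Ms = methanesulfonyl.

**Route**

Step 1
Reactants: 1 (S)-4-benzyl-2-oxazolidinone; 2 pent-4-enoyl chloride
Product: 4 (S)-4-benzyl-3-(pent-4-enoyl)oxazolidin-2-one, via N-lithio oxazolidinone 3 (not isolated)
Conditions: n-BuLi, THF, −78 °C; then 2, −78 → 0 °C
Reagents that add atoms: none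
Why: N-acylation of the lithiated oxazolidinone by the acid chloride (nucleophilic acyl substitution) is clean and touches no stereocentre.

Step 2
Reactants: 4 (S)-4-benzyl-3-(pent-4-enoyl)oxazolidin-2-one; 5 4-benzyloxy-3-methoxybenzaldehyde
Product: 8 (S)-4-benzyl-3-[(2S)-2-[(S)-(ArBn)(hydroxy)methyl]pent-4-enoyl]oxazolidin-2-one, via Z-dibutylboron enolate 6 (not isolated), via dibutylboron aldolate 7 (not isolated)
Conditions: Bu2BOTf, iPr2NEt, CH2Cl2, 0 °C; then 5, −78 → 0 °C; pH 7 buffer, MeOH, 30% H2O2, 0 °C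
Reagents that add atoms: none
Why: Evans syn-aldol: the Z-boron enolate reacts through a chair Zimmerman–Traxler transition state with the auxiliary benzyl group shielding one enolate face, giving the (2S,3S) syn adduct that fixes C5 and C6 (the syn relationship becomes the exo aryl).

Step 3
Reactants: 8 Evans syn-aldol adduct
Product: 9 (S)-4-benzyl-3-[(2S)-2-[(S)-(ArBn)(TBS-oxy)methyl]pent-4-enoyl]oxazolidin-2-one
Conditions: TBSOTf, 2,6-lutidine, CH2Cl2, 0 °C
Reagents that add atoms: tert-butyldimethylsilyl triflate CC(C)(C)[Si](C)(C)OS(=O)(=O)C(F)(F)F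
Why: Silylation of the secondary alcohol with a silyl triflate keeps the benzylic oxygen out of the later lactol formation and stops retro-aldol.

Step 4
Reactants: 9 silylated aldol adduct
Product: 10 (2R)-2-[(S)-(ArBn)(TBS-oxy)methyl]pent-4-en-1-ol
Conditions: LiBH4, H2O (1 equiv), Et2O, 0 °C
Reagents that add atoms: none
Why: Reductive cleavage of the N-acyl oxazolidinone by hydride attack at the exocyclic carbonyl gives the primary alcohol without touching alkene, silyl ether or benzyl ether (the descriptor at C5 changes by priority only).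

Step 5
Reactants: 10 (2R)-2-[(S)-(ArBn)(TBS-oxy)methyl]pent-4-en-1-ol
Product: 13 (4R)-4-[(S)-(ArBn)(TBS-oxy)methyl]tetrahydrofuran-2-ol (anomer mixture), via vicinal diol 11 (not isolated), via hydroxy aldehyde 12 (not isolated)
Conditions: OsO4 (2 mol %), NaIO4 (4 equiv), 2,6-lutidine, dioxane/H2O 3:1, rt
Reagents that add atoms: osmium tetroxide O=[Os](=O)(=O)=O; sodium periodate [Na+].[O-]I(=O)(=O)=O (the new oxygen comes from OsO4, which NaIO4 restores)
Why: Lemieux–Johnson oxidation (dihydroxylation then glycol cleavage) of the only alkene gives the aldehyde, which the primary alcohol traps as the five-membered lactol.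

Step 6
Reactants: 13 lactol
Product: 14 (4R)-4-[(S)-(ArBn)(TBS-oxy)methyl]dihydrofuran-2(3H)-one
Conditions: TEMPO (10 mol %), PhI(OAc)2 (1.5 equiv), CH2Cl2, rt
Reagents that add atoms: none
Why: Oxoammonium (TEMPO) oxidation of a lactol to the γ-lactone is near-neutral, and the only ring stereocentre is β to the carbonyl and cannot epimerise.

Step 7
Reactants: 14 benzyl-protected lactone
Product: 15 (4R)-4-[(S)-(4-hydroxy-3-methoxyphenyl)(TBS-oxy)methyl]dihydrofuran-2(3H)-one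
Conditions: H2 (1 atm), 10% Pd/C, EtOAc, rt
Reagents that add atoms: none
Why: Hydrogenolysis of the aryl benzyl ether is far faster than cleavage of the secondary benzylic silyl ether in neutral EtOAc, and is placed where no alkene is present.

Step 8
Reactants: 15 phenol lactone
Product: 16 (4R)-4-[(S)-(ArPren)(TBS-oxy)methyl]dihydrofuran-2(3H)-one
Conditions: prenyl bromide, K2CO3, acetone, 50 °C
Reagents that add atoms: prenyl bromide (1-bromo-3-methylbut-2-ene) CC(C)=CCBr
Why: Williamson ether synthesis (phenoxide SN2 on a primary allylic bromide) leaves lactone and silyl ether alone, and every later step is basic or fluoride-based so the prenyl ether survives.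

Step 9
Reactants: 17 vanillin
Product: 18 3-methoxy-4-(triisopropylsilyloxy)benzaldehyde
Conditions: TIPSCl, imidazole, DMF, rt
Reagents that add atoms: chlorotriisopropylsilane CC(C)[Si](Cl)(C(C)C)C(C)C
Why: Phenol silylation; the aryl TIPS ether withstands amide base, LiAlH4 and MsCl but falls to fluoride in the last step.

Step 10
Reactants: 16 prenyl lactone; 18 TIPS-vanillin
Product: 21 (3S,4R)-3-[(R)-(ArTIPS)(hydroxy)methyl]-4-[(S)-(ArPren)(TBS-oxy)methyl]dihydrofuran-2(3H)-one, via lithium enolate 19 (not isolated), via lithium aldolate 20 (not isolated)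
Conditions: LiN(iPr)2, THF, −78 °C; then 18, −78 °C; AcOH quench at −78 °C
Reagents that add atoms: none
Why: Lithium-enolate aldol: the aldehyde adds anti to the bulky C4 substituent (3,4-trans, sets C1) and the ring-locked E-enolate reacts through a closed Zimmerman–Traxler chair to give the anti carbinol (sets C2 as R, the future endo aryl), the minor syn epimer being removed by chromatography.

Step 11
Reactants: 21 aldol lactone
Product: 22 (3S,4R)-3-[(R)-(ArTIPS)(TBS-oxy)methyl]-4-[(S)-(ArPren)(TBS-oxy)methyl]dihydrofuran-2(3H)-one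
Conditions: TBSOTf, 2,6-lutidine, CH2Cl2, −78 → 0 °C
Reagents that add atoms: tert-butyldimethylsilyl triflate CC(C)(C)[Si](C)(C)OS(=O)(=O)C(F)(F)F
Why: Silylation of the aldol hydroxyl blocks retro-aldol during hydride reduction and keeps this benzylic oxygen from being sulfonylated later.

Step 12
Reactants: 22 bis-silylated lactone
Product: 23 (2R,3R)-2-[(R)-(ArTIPS)(TBS-oxy)methyl]-3-[(S)-(ArPren)(TBS-oxy)methyl]butane-1,4-diol
Conditions: LiAlH4, THF, 0 °C, 30 min
Reagents that add atoms: none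
Why: Hydride reduction of the lactone to the 1,4-diol is fast at 0 °C, where silyl ethers and the prenyl ether are inert, and involves no stereocentre.

Step 13
Reactants: 23 diol
Product: 24 (2R,3R)-2-[(R)-(ArTIPS)(TBS-oxy)methyl]-3-[(S)-(ArPren)(TBS-oxy)methyl]butane-1,4-diyl dimethanesulfonate
Conditions: MsCl (2.5 equiv), Et3N, CH2Cl2, −20 → 0 °C
Reagents that add atoms: methanesulfonyl chloride CS(Cl)(=O)=O
Why: Sulfonylation (sulfene pathway) of both primary alcohols is much faster at −20 °C than cyclisation of a monomesylate, and only primary carbons become electrophilic.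

Step 14
Reactants: 24 dimesylate
Product: 27 4-[(1R,3aR,4S,6aR)-4-(ArPren)tetrahydro-1H,3H-furo[3,4-c]furan-1-yl]-2-methoxyphenol (target), via desilylated dimesylate 25 (not isolated), via tetrahydrofuran mesylate 26 (not isolated)
Conditions: Bu4NF (5 equiv), THF (0.01 M), 0 °C → rt (40 °C if slow); NH4Cl work-up
Reagents that add atoms: none
Why: Fluoride desilylation frees the two benzylic alkoxides, each of which displaces the only mesylate it can reach through a five-membered transition state (intramolecular Williamson, 5-exo-tet); substitution occurs only at C4 and C8, so all four stereocentres are retained, and the phenol is unmasked in the same operation.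

**Compound list**
1 | (S)-4-benzyl-2-oxazolidinone | O=C1N[C@@H](Cc2ccccc2)CO1 | starting material
2 | pent-4-enoyl chloride | C=CCCC(Cl)=O | starting material
3 | N-lithio-(S)-4-benzyl-2-oxazolidinone (formed in the flask) | [Li]N1[C@@H](Cc2ccccc2)COC1=O | intermediate
4 | (S)-4-benzyl-3-(pent-4-enoyl)oxazolidin-2-one | C=CCCC(=O)N1[C@@H](Cc2ccccc2)COC1=O | intermediate
5 | 4-benzyloxy-3-methoxybenzaldehyde (O-benzylvanillin) | O=Cc1ccc(OCc2ccccc2)c(OC)c1 | starting material
6 | Z-dibutylboron enolate of 4 (formed in the flask) | C=CC/C=C(\OB(CCCC)CCCC)N1[C@@H](Cc2ccccc2)COC1=O | intermediate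
7 | dibutylboron aldolate of 8 (formed in the flask) | O=C1OC[C@H](Cc2ccccc2)N1C(=O)[C@@H](CC=C)[C@H](OB(CCCC)CCCC)c1ccc(OCc2ccccc2)c(OC)c1 | intermediate
8 | (S)-4-benzyl-3-[(2S)-2-[(S)-(ArBn)(hydroxy)methyl]pent-4-enoyl]oxazolidin-2-one | O=C1OC[C@H](Cc2ccccc2)N1C(=O)[C@@H](CC=C)[C@H](O)c1ccc(OCc2ccccc2)c(OC)c1 | intermediate
9 | (S)-4-benzyl-3-[(2S)-2-[(S)-(ArBn)(TBS-oxy)methyl]pent-4-enoyl]oxazolidin-2-one | O=C1OC[C@H](Cc2ccccc2)N1C(=O)[C@@H](CC=C)[C@H](O[Si](C)(C)C(C)(C)C)c1ccc(OCc2ccccc2)c(OC)c1 | intermediate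
10 | (2R)-2-[(S)-(ArBn)(TBS-oxy)methyl]pent-4-en-1-ol | OC[C@@H](CC=C)[C@H](O[Si](C)(C)C(C)(C)C)c1ccc(OCc2ccccc2)c(OC)c1 | intermediate
11 | (4R)-4-[(S)-(ArBn)(TBS-oxy)methyl]pentane-1,2,5-triol, both C2 epimers (formed in the flask) | OC[C@@H](CC(O)CO)[C@H](O[Si](C)(C)C(C)(C)C)c1ccc(OCc2ccccc2)c(OC)c1 | intermediate
12 | (3R,4S)-4-(ArBn)-4-(TBS-oxy)-3-(hydroxymethyl)butanal (formed in the flask) | OC[C@@H](CC=O)[C@H](O[Si](C)(C)C(C)(C)C)c1ccc(OCc2ccccc2)c(OC)c1 | intermediate
13 | (4R)-4-[(S)-(ArBn)(TBS-oxy)methyl]tetrahydrofuran-2-ol, both anomers | OC1C[C@@H]([C@H](O[Si](C)(C)C(C)(C)C)c2ccc(OCc3ccccc3)c(OC)c2)CO1 | intermediate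
14 | (4R)-4-[(S)-(ArBn)(TBS-oxy)methyl]dihydrofuran-2(3H)-one | O=C1C[C@@H]([C@H](O[Si](C)(C)C(C)(C)C)c2ccc(OCc3ccccc3)c(OC)c2)CO1 | intermediate
15 | (4R)-4-[(S)-(4-hydroxy-3-methoxyphenyl)(TBS-oxy)methyl]dihydrofuran-2(3H)-one | O=C1C[C@@H]([C@H](O[Si](C)(C)C(C)(C)C)c2ccc(O)c(OC)c2)CO1 | intermediate
16 | (4R)-4-[(S)-(ArPren)(TBS-oxy)methyl]dihydrofuran-2(3H)-one | O=C1C[C@@H]([C@H](O[Si](C)(C)C(C)(C)C)c2ccc(OCC=C(C)C)c(OC)c2)CO1 | intermediate
17 | vanillin (4-hydroxy-3-methoxybenzaldehyde) | O=Cc1ccc(O)c(OC)c1 | starting material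
18 | 3-methoxy-4-(triisopropylsilyloxy)benzaldehyde | O=Cc1ccc(O[Si](C(C)C)(C(C)C)C(C)C)c(OC)c1 | intermediate
19 | lithium enolate of 16 (formed in the flask) | [Li]OC1=C[C@@H]([C@H](O[Si](C)(C)C(C)(C)C)c2ccc(OCC=C(C)C)c(OC)c2)CO1 | intermediate
20 | lithium aldolate of 21 (formed in the flask) | O=C1OC[C@H]([C@H](O[Si](C)(C)C(C)(C)C)c2ccc(OCC=C(C)C)c(OC)c2)[C@H]1[C@@H](O[Li])c1ccc(O[Si](C(C)C)(C(C)C)C(C)C)c(OC)c1 | intermediate
21 | (3S,4R)-3-[(R)-(ArTIPS)(hydroxy)methyl]-4-[(S)-(ArPren)(TBS-oxy)methyl]dihydrofuran-2(3H)-one | O=C1OC[C@H]([C@H](O[Si](C)(C)C(C)(C)C)c2ccc(OCC=C(C)C)c(OC)c2)[C@H]1[C@@H](O)c1ccc(O[Si](C(C)C)(C(C)C)C(C)C)c(OC)c1 | intermediate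
22 | (3S,4R)-3-[(R)-(ArTIPS)(TBS-oxy)methyl]-4-[(S)-(ArPren)(TBS-oxy)methyl]dihydrofuran-2(3H)-one | O=C1OC[C@H]([C@H](O[Si](C)(C)C(C)(C)C)c2ccc(OCC=C(C)C)c(OC)c2)[C@H]1[C@@H](O[Si](C)(C)C(C)(C)C)c1ccc(O[Si](C(C)C)(C(C)C)C(C)C)c(OC)c1 | intermediate
23 | (2R,3R)-2-[(R)-(ArTIPS)(TBS-oxy)methyl]-3-[(S)-(ArPren)(TBS-oxy)methyl]butane-1,4-diol | COc1cc(ccc1O[Si](C(C)C)(C(C)C)C(C)C)[C@H](O[Si](C)(C)C(C)(C)C)[C@@H](CO)[C@H](CO)[C@H](O[Si](C)(C)C(C)(C)C)c1ccc(OCC=C(C)C)c(OC)c1 | intermediate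
24 | (2R,3R)-2-[(R)-(ArTIPS)(TBS-oxy)methyl]-3-[(S)-(ArPren)(TBS-oxy)methyl]butane-1,4-diyl dimethanesulfonate | COc1cc(ccc1O[Si](C(C)C)(C(C)C)C(C)C)[C@H](O[Si](C)(C)C(C)(C)C)[C@@H](COS(C)(=O)=O)[C@H](COS(C)(=O)=O)[C@H](O[Si](C)(C)C(C)(C)C)c1ccc(OCC=C(C)C)c(OC)c1 | intermediate
25 | (2R,3R)-2-[(R)-hydroxy(4-hydroxy-3-methoxyphenyl)methyl]-3-[(S)-hydroxy(ArPren)methyl]butane-1,4-diyl dimethanesulfonate (formed in the flask) | COc1cc(ccc1O)[C@H](O)[C@@H](COS(C)(=O)=O)[C@H](COS(C)(=O)=O)[C@H](O)c1ccc(OCC=C(C)C)c(OC)c1 | intermediate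
26 | [(2R,3R,4R)-2-(4-hydroxy-3-methoxyphenyl)-4-[(S)-hydroxy(ArPren)methyl]tetrahydrofuran-3-yl]methyl methanesulfonate (formed in the flask) | COc1cc(ccc1O)[C@@H]1OC[C@H]([C@H](O)c2ccc(OCC=C(C)C)c(OC)c2)[C@@H]1COS(C)(=O)=O | intermediate
27 | 4-[(1R,3aR,4S,6aR)-4-[3-methoxy-4-(3-methylbut-2-enyloxy)phenyl]tetrahydro-1H,3H-furo[3,4-c]furan-1-yl]-2-methoxyphenol | COc1cc([C@@H]2OC[C@H]3[C@@H]2CO[C@@H]3c2ccc(OCC=C(C)C)c(OC)c2)ccc1O | target

**Count**
Total steps: 14. Longest linear sequence: 13 steps (steps 1–8 and 10–14, from 1 to 27); step 9 is a one-step side branch.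

**Steps most likely to fail, with fallbacks**

Step 10. The trans-3,4 outcome is secure, but the anti:syn ratio at the new carbinol C2 may be modest and the adduct can revert by retro-aldol. The fallback takes the C2 configuration out of the aldol. It sets out from lactone 16 and aldehyde 18: the aldol is run as before and the unseparated mixture of 21 and its carbinol epimer (3S,4R)-3-[(S)-(ArTIPS)(hydroxy)methyl]-4-[(S)-(ArPren)(TBS-oxy)methyl]dihydrofuran-2(3H)-one F1 is oxidised with Dess–Martin periodinane and NaHCO3 in CH2Cl2 to the single α-aroyl lactone (3S,4R)-3-[3-methoxy-4-(triisopropylsilyloxy)benzoyl]-4-[(S)-(ArPren)(TBS-oxy)methyl]dihydrofuran-2(3H)-one F2. The 3,4-trans arrangement is the thermodynamic one, so enolisation of this β-keto lactone does no harm. F2 is then reduced under catalyst control by Noyori transfer hydrogenation (RuCl[(R,R)-TsDPEN](p-cymene), HCO2H/Et3N 5:2, rt), which should deliver hydride to the aryl ketone face that gives the (R)-carbinol; the sense is assigned by analogy with simple aryl ketones. The fallback comes back to the route at 21.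

Step 14. Three silyl groups must fall and two rings must close in one pot. The phenoxide is freed first and could be alkylated intermolecularly, and the two hindered benzylic silyl ethers may cleave slowly while the mesylates are exposed to fluoride. The fallback closes the rings one at a time and sets out from aldol 21, leaving its hydroxyl free. LiAlH4 in THF at 0 °C gives the triol (2R,3R)-2-[(R)-(ArTIPS)(hydroxy)methyl]-3-[(S)-(ArPren)(TBS-oxy)methyl]butane-1,4-diol F3. MsCl (2.1 equiv) in pyridine/CH2Cl2 at −20 °C sulfonylates only the two primary alcohols to the dimesylate (2R,3R)-2-[(R)-(ArTIPS)(hydroxy)methyl]-3-[(S)-(ArPren)(TBS-oxy)methyl]butane-1,4-diyl dimethanesulfonate F4. On warming to rt the free C2 hydroxyl closes ring A to give [(2R,3R,4R)-2-(ArTIPS)-4-[(S)-(ArPren)(TBS-oxy)methyl]tetrahydrofuran-3-yl]methyl methanesulfonate F5, which can be purified. Bu4NF in THF then has only one alkyl silyl ether and the aryl silyl ether to remove; it comes back to the route at 26, which closes ring B to 27.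

Step 4. With the hindered α-branched β-silyloxy imide, hydride can open the oxazolidinone ring instead of cleaving the exocyclic acyl group. The fallback reduces before protecting and sets out from the free aldol 8, whose hydroxyl directs clean exocyclic cleavage. LiBH4 in THF/MeOH at 0 °C gives (1S,2R)-2-allyl-1-(ArBn)propane-1,3-diol F6. TBSOTf (2.3 equiv) and 2,6-lutidine give the bis-silyl ether tert-butyl{[(2R)-2-[(S)-(ArBn)(TBS-oxy)methyl]pent-4-enyl]oxy}dimethylsilane F7. Selective removal of the primary silyl ether with HF·pyridine in pyridine/THF at 0 °C comes back to the route at 10.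

**Further compounds**
F1 | step 10 | (3S,4R)-3-[(S)-(ArTIPS)(hydroxy)methyl]-4-[(S)-(ArPren)(TBS-oxy)methyl]dihydrofuran-2(3H)-one | O=C1OC[C@H]([C@H](O[Si](C)(C)C(C)(C)C)c2ccc(OCC=C(C)C)c(OC)c2)[C@H]1[C@H](O)c1ccc(O[Si](C(C)C)(C(C)C)C(C)C)c(OC)c1
F2 | step 10 | (3S,4R)-3-[3-methoxy-4-(triisopropylsilyloxy)benzoyl]-4-[(S)-(ArPren)(TBS-oxy)methyl]dihydrofuran-2(3H)-one | O=C1OC[C@H]([C@H](O[Si](C)(C)C(C)(C)C)c2ccc(OCC=C(C)C)c(OC)c2)[C@H]1C(=O)c1ccc(O[Si](C(C)C)(C(C)C)C(C)C)c(OC)c1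
F3 | step 14 | (2R,3R)-2-[(R)-(ArTIPS)(hydroxy)methyl]-3-[(S)-(ArPren)(TBS-oxy)methyl]butane-1,4-diol | COc1cc(ccc1O[Si](C(C)C)(C(C)C)C(C)C)[C@H](O)[C@@H](CO)[C@H](CO)[C@H](O[Si](C)(C)C(C)(C)C)c1ccc(OCC=C(C)C)c(OC)c1
F4 | step 14 | (2R,3R)-2-[(R)-(ArTIPS)(hydroxy)methyl]-3-[(S)-(ArPren)(TBS-oxy)methyl]butane-1,4-diyl dimethanesulfonate | COc1cc(ccc1O[Si](C(C)C)(C(C)C)C(C)C)[C@H](O)[C@@H](COS(C)(=O)=O)[C@H](COS(C)(=O)=O)[C@H](O[Si](C)(C)C(C)(C)C)c1ccc(OCC=C(C)C)c(OC)c1
F5 | step 14 | [(2R,3R,4R)-2-(ArTIPS)-4-[(S)-(ArPren)(TBS-oxy)methyl]tetrahydrofuran-3-yl]methyl methanesulfonate | COc1cc(ccc1O[Si](C(C)C)(C(C)C)C(C)C)[C@@H]1OC[C@H]([C@H](O[Si](C)(C)C(C)(C)C)c2ccc(OCC=C(C)C)c(OC)c2)[C@@H]1COS(C)(=O)=O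
F6 | step 4 | (1S,2R)-2-allyl-1-(ArBn)propane-1,3-diol | OC[C@@H](CC=C)[C@H](O)c1ccc(OCc2ccccc2)c(OC)c1
F7 | step 4 | tert-butyl{[(2R)-2-[(S)-(ArBn)(TBS-oxy)methyl]pent-4-enyl]oxy}dimethylsilane | CC(C)(C)[Si](C)(C)OC[C@@H](CC=C)[C@H](O[Si](C)(C)C(C)(C)C)c1ccc(OCc2ccccc2)c(OC)c1
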